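## Analysis of the target

The target 22 is a flavonol: a chromen-4-one (rings A and C) with an aryl group (ring B) on C2 and a hydroxyl on C3. It is planar and has no stereocenter, so the problem is entirely one of oxygenation pattern. Ring A is 5-hydroxy-7,8-dimethoxy and ring B is 2',4'-dihydroxy-5'-methoxy; three methyl ethers must survive while four hydroxyls (C3, C5, C2', C4') end up free. The sensitive parts are the 3-hydroxy-4-pyranone (a chelating, easily oxidised enolised diketone), the pyranone ring itself (opened by hydroxide at C2), and two very electron-rich benzene rings that are readily halogenated or oxidised. The synthesis is hard for three reasons. The oxidative chalcone route to flavonols is unreliable when ring A carries a substituent at C5 (aurones form) and ring B an ortho oxygen. The C8 oxygen is awkward to introduce late. The C5 oxygen must be told apart from those at C7 and C8. The strategy rests on C3: it is the only ring C carbon bonded to neither ring A, ring B nor O1, it lies between C2 and C4, and it carries a heteroatom. Removing it contracts ring C to a furan and leaves a 2-arylbenzofuran-3-ol with every other atom in place. The enol ether bond of that furan (flavone C2 and C4, benzofuran C2 and C3) is the most electron-rich π bond of the molecule, so C3 can be put back as a halogen-bearing carbene carbon.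

## Retrosynthetic reasoning

**22 from 21.** The last step breaks only O–alkyl bonds: the C5 methyl ether and the two isopropyl ethers on ring B of 21. The C5 methoxy is the only methyl ether peri to the C4 carbonyl, so a boron trihalide held in a six-membered chelate removes it selectively. Secondary alkyl aryl ethers ionise under the same Lewis acid much faster than the three remaining methyl ethers. One operation therefore frees three hydroxyls, and no hydrogenation is needed.

**21 from 20 from 19.** The C3–O bond is traced to a C3–B bond and that to the C3–Br bond of 19. The oxygen cannot arrive on the carbene carbon, because the ring expansion depends on a halide leaving from that carbon. The halogen left behind is used as the handle: Miyaura borylation under acetate (too weak a base to open the pyranone), then mild peroxide oxidation. Direct displacement with hydroxide is rejected because hydroxide adds at C2.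

**19 from 15 and 16.** This is the central cut. C3 is removed together with its two ring bonds (C2–C3 and C3–C4), leaving silyloxybenzofuran 15 and the one-carbon reagent 16. Any other cut in ring C leads back to chalcone or diketone chemistry with the problems named above. This one leaves an aromatic precursor with all seven oxygens placed. The forward reaction must send the dihalocarbene from 16 to the enol ether bond only, and the adduct must open toward the six-membered ring with loss of halide and silyl.

**15 from 13 via 14.** The benzofuran C2–C3 bond and the O–Si bond are cut. Forward, a benzylic carbanion generated next to the ether oxygen of 13 acylates itself on the ortho ester (5-exo-trig), and enolate 14 is silylated in the same flask because the neutral 2-arylbenzofuranone autoxidises at C2. The bond made here is the one into which the key step inserts C3. Two design choices follow. The base must be a lithium dialkylamide, since a silazide is too weak for a benzyl ether C–H on a ring with three donors. Ring B is protected as isopropyl ethers, since benzyl ethers would offer two more, and more acidic, benzylic positions.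

**13 from 4 and 12.** The benzylic C–O bond is cut. A Mitsunobu coupling of phenol 4 with alcohol 12 is preferred to alkylation with the corresponding benzylic halide, because a 2,4-dialkoxybenzyl halide ionises and self-condenses on handling.

**4 from 3 from 1 via 2.** The ester carbon is introduced at the ring position of 1 that lies between two methoxy groups, by directed lithiation (2) and acylation. The phenol of 4 is then freed by chelation-controlled removal of the one ortho methyl that is also buttressed by a neighbouring methoxy. The whole 1,2,3,5-oxygen pattern of ring A is bought with 1.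

**12 from 11 from 9 (via 10) from 8 from 6 (via 7) from 5.** The aldehyde carbon of 5 is exchanged for oxygen by Baeyer–Villiger oxidation, which sets the 1,2,4-trioxygenated pattern of 9 with the methyl ether already distinguished. One carbon is returned by Vilsmeier–Haack formylation at the position para to one isopropoxy group and ortho to the other, and is reduced to the alcohol.

## Alternatives that were turned down

**Alternative 1:** The C2–C1' bond is cut. Forward, the tethered aryl bromide A2, in which a formaldehyde acetal links the C3 oxygen of a chromone to the future C2' oxygen, undergoes palladium-catalysed intramolecular C–H arylation at C2. This gives the dioxepine-bridged flavonol A1.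
- For: the C3 oxygen is present from the start, the tether enforces C2 selectivity and protects two hydroxyls at once, and the route is convergent. On convergence and on avoiding a late C3 oxidation it is stronger than the chosen route.
- Against: the unsymmetrical acetal between an enolic 3-hydroxychromone and a phenol is awkward to make cleanly. The C–H metalation must pass through an eight-membered palladacycle to close a seven-membered ring. The 3-oxygenated chromone half of A2 needs its own multistep synthesis. The end game needs three different deprotections (acetal, benzyl, C5 methyl).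
- Comparison: the chosen route is more linear, but its fragments are joined by classical reactions, it has no medium ring, and its ring-forming step also delivers the C3 handle.

**Alternative 2:** O1–C8a, C4–C4a and O1–C2 are cut. Forward, fluoride releases an aryne from A5; the carboxylate of propiolic acid A4 adds at the future C8a, the aryl anion takes the acyl group, and the resulting phenoxide closes onto the ynone to give flavone A3.
- For: three bonds and ring C form in one operation from two fragments, and the alkoxy group next to the aryne directs the addition correctly. On bonds formed per step it is stronger than the chosen route.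
- Against: A3 lacks both the C8 and the C3 oxygen. Two late oxidations of an electron-rich flavone would follow (a persulfate hydroxylation para to the freed C5 hydroxyl, which is typically inefficient, and a C3 hydroxylation), plus a selective methylation. A5 itself needs several steps, and the hydroxyaryl ynone can close 5-exo to an aurone.
- Comparison: the chosen route buys all ring A oxygens with 1 and needs three steps after its key step; Alternative 2 needs about twice as many.

**Alternative 3:** C4a–C5 is cut and ring A is built last on a pyranone derived from kojic acid A8. Forward, heating β-keto ester A7 expels the ester alcohol to give an acylketene, whose dienol closes by 6π electrocyclisation onto the pyranone double bond and aromatises to A6.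
- For: the C3 oxygen is native to A8, and ring A emerges with C5–OH free and the C7 and C8 oxygens differentiated, so neither a late C3 oxidation nor a peri demethylation is needed. On both points it is stronger than the chosen route.
- Against: it constructs a benzene ring that can be bought fully oxygenated. A7 requires arylation of the pyranone and a long elaboration of the hydroxymethyl arm. The pyranone double bond is a reluctant 2π partner. A regioselective C7 methylation and three debenzylations still follow.
- Comparison: the chosen route is shorter and keeps the uncertainty in one step on a precursor made by routine chemistry.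

Key step: step 10

Remark: 1, 5 and 16 are taken as commercial, and the ring B phenols are carried as isopropyl ethers because these have no acidic benzylic hydrogens and fall in the same BCl3 step that frees the C5 hydroxyl.

## Route

Step 1
Reactants: 1 1,2,3,5-tetramethoxybenzene
Product: 3 methyl 2,3,4,6-tetramethoxybenzoate, via 2,3,4,6-tetramethoxyphenyllithium 2 (not isolated)
Conditions: n-BuLi, TMEDA, THF, 0 °C; then added to excess ClCO2Me, THF, −78 °C
Reagents that add atoms: methyl chloroformate, COC(=O)Cl
Why: Directed ortho-metalation; C4–H lies between two methoxy groups and is the most acidic ring hydrogen, and C4 and C6 are equivalent by symmetry. Inverse addition to excess chloroformate, together with the two flanking methoxy groups, should suppress double addition.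

Step 2
Reactants: 3 methyl 2,3,4,6-tetramethoxybenzoate
Product: 4 methyl 2-hydroxy-3,4,6-trimethoxybenzoate
Conditions: BCl3 (1.2 equiv), CH2Cl2, −78 → 0 °C; then H2O
Reagents that add atoms: none
Why: Chelation-controlled ether cleavage; boron bridges the ester carbonyl and an ortho methoxy oxygen and chloride removes the methyl. The C2 methoxy is buttressed by the C3 methoxy, twisted out of plane and more basic, so it should be cleaved before the C6 methoxy; one equivalent at low temperature stops at the monophenol.

Step 3
Reactants: 5 isovanillin (3-hydroxy-4-methoxybenzaldehyde)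
Product: 6 3-isopropoxy-4-methoxybenzaldehyde
Conditions: iPrBr, K2CO3, DMF, 60 °C
Reagents that add atoms: 2-bromopropane, CC(C)Br
Why: Williamson ether synthesis on a phenoxide in a dipolar aprotic solvent, where substitution outruns elimination of the secondary bromide.

Step 4
Reactants: 6 3-isopropoxy-4-methoxybenzaldehyde
Product: 8 3-isopropoxy-4-methoxyphenol, via 3-isopropoxy-4-methoxyphenyl formate 7 (not isolated)
Conditions: mCPBA, CH2Cl2, 0 °C → rt; then K2CO3, MeOH, rt
Reagents that add atoms: 3-chloroperoxybenzoic acid (mCPBA), O=C(OO)c1cccc(Cl)c1
Why: Baeyer–Villiger oxidation; the electron-rich aryl group with a para methoxy migrates in preference to hydride, and the aryl formate is methanolysed to the phenol.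

Step 5
Reactants: 8 3-isopropoxy-4-methoxyphenol
Product: 9 2,4-diisopropoxy-1-methoxybenzene
Conditions: iPrBr, K2CO3, DMF, 60 °C
Reagents that add atoms: 2-bromopropane, CC(C)Br
Why: Williamson ether synthesis, as in step 3.

Step 6
Reactants: 9 2,4-diisopropoxy-1-methoxybenzene
Product: 11 2,4-diisopropoxy-5-methoxybenzaldehyde, via aryl iminium chloride 10 (not isolated)
Conditions: POCl3, DMF, 0 → 60 °C; then ice–water
Reagents that add atoms: N,N-dimethylformamide, CN(C)C=O; water, O
Why: Vilsmeier–Haack formylation. C5 is para to one isopropoxy group, ortho to the other and unhindered; C3 is crowded between two isopropoxy groups and C6 is activated only by the methoxy, so substitution should occur at C5, as it does for 1,2,4-trimethoxybenzene.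

Step 7
Reactants: 11 2,4-diisopropoxy-5-methoxybenzaldehyde
Product: 12 (2,4-diisopropoxy-5-methoxyphenyl)methanol
Conditions: NaBH4, MeOH, 0 °C
Reagents that add atoms: none
Why: Hydride reduction of an aromatic aldehyde; nothing else in the molecule is reducible.

Step 8
Reactants: 4 methyl 2-hydroxy-3,4,6-trimethoxybenzoate; 12 (2,4-diisopropoxy-5-methoxyphenyl)methanol
Product: 13 methyl 2-[(2,4-diisopropoxy-5-methoxyphenyl)methoxy]-3,4,6-trimethoxybenzoate
Conditions: PPh3, DIAD, THF, 0 °C → rt
Reagents that add atoms: none
Why: Mitsunobu etherification; the salicylate phenol is acidic enough to protonate the betaine, and the primary benzylic oxyphosphonium is displaced by the phenoxide at oxygen. The alcohol is used so that the unstable electron-rich benzylic halide is never handled.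

Step 9
Reactants: 13 methyl 2-[(2,4-diisopropoxy-5-methoxyphenyl)methoxy]-3,4,6-trimethoxybenzoate
Product: 15 2-(2,4-diisopropoxy-5-methoxyphenyl)-3-(tert-butyldimethylsilyloxy)-4,6,7-trimethoxybenzofuran, via lithium benzofuran-3-olate 14 (not isolated)
Conditions: LiN(iPr)2 (2.5 equiv), THF, −78 → 0 °C; then TBSCl, DMPU, −78 °C → rt
Reagents that add atoms: tert-butyldimethylsilyl chloride, CC(C)(C)[Si](C)(C)Cl
Why: Anionic cyclisation; the amide, guided by the ester carbonyl, removes a benzylic hydrogen next to the ether oxygen and the carbanion acylates itself on the ester (5-exo-trig, Dieckmann-type). The second equivalent of base converts the ketone into aromatic enolate 14, which the silyl chloride traps on oxygen because that gives the benzofuran. Isopropyl ethers offer no competing benzylic site, and trapping in the flask avoids autoxidation of the ketone at C2.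

Step 10
Reactants: 15 2-(2,4-diisopropoxy-5-methoxyphenyl)-3-(tert-butyldimethylsilyloxy)-4,6,7-trimethoxybenzofuran; 16 bromoform
Product: 19 3-bromo-2-(2,4-diisopropoxy-5-methoxyphenyl)-5,7,8-trimethoxychromen-4-one, via gem-dibromocyclopropane adduct 17 (not isolated), via 3-bromo-4-silyloxybenzopyrylium bromide 18 (not isolated)
Conditions: KOtBu (added slowly), toluene–hexane, −20 °C → rt
Reagents that add atoms: none
Why: KOtBu deprotonates 16 and the tribromomethyl anion loses bromide to give dibromocarbene, an electrophile that adds to the most electron-rich π bond of 15, the C2=C3 enol ether bond bearing both O1 and the silyloxy group (flavone C2 and C4), giving the cis-fused gem-dibromocyclopropane 17 by [2+1] cycloaddition. The ring-fusion bond of 17 then breaks in a disrotatory two-electron electrocyclic opening concerted with departure of the bromide that lies over the furan ring, so the five-membered ring grows into the six-membered 3-bromo-4-silyloxybenzopyrylium 18, stabilised by O1 at one terminus and the silyloxy oxygen at the other; ring C is thus closed by ring expansion, not by cyclisation. tert-Butoxide takes the silyl group from oxygen and leaves the neutral 3-bromochromen-4-one 19, in which the carbene carbon has become C3 and the bonds C2–C3 and C3–C4 are new. The closest known reactions are the dihalocarbene ring expansion of cyclic silyl enol ethers to 2-halo-enones (indanone silyl enol ethers to 2-halo-1-naphthols included) and the Ciamician–Dennstedt expansion of indoles and benzofurans. No stereocenter remains, since the two sp3 carbons of 17 are flattened again on opening. The step needs chemoselectivity for the enol ether bond over the two alkoxy-substituted benzene rings, which the two oxygen donors on that bond and the weak aromaticity of the furan provide; it also needs the silyl ether to outlast the alkoxide until the carbene has added, for which the bulky silyl group, the non-polar solvent, the low temperature and the slow addition of base are chosen.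

Step 11
Reactants: 19 3-bromo-2-(2,4-diisopropoxy-5-methoxyphenyl)-5,7,8-trimethoxychromen-4-one
Product: 20 2-(2,4-diisopropoxy-5-methoxyphenyl)-5,7,8-trimethoxy-3-(4,4,5,5-tetramethyl-1,3,2-dioxaborolan-2-yl)chromen-4-one
Conditions: B2pin2, Pd(dppf)Cl2 (dppf = 1,1'-bis(diphenylphosphino)ferrocene, 5 mol %), KOAc, 1,4-dioxane, 90 °C
Reagents that add atoms: bis(pinacolato)diboron, CC1(C)OB(OC1(C)C)B1OC(C)(C)C(C)(C)O1
Why: Miyaura borylation; zerovalent palladium inserts into the activated alkenyl C3–Br bond, acetate mediates transmetalation from the diboron, and reductive elimination forms C3–B. Acetate is too weak a base to open the pyranone or to promote Suzuki coupling of the product with 19.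

Step 12
Reactants: 20 2-(2,4-diisopropoxy-5-methoxyphenyl)-5,7,8-trimethoxy-3-(4,4,5,5-tetramethyl-1,3,2-dioxaborolan-2-yl)chromen-4-one
Product: 21 2-(2,4-diisopropoxy-5-methoxyphenyl)-3-hydroxy-5,7,8-trimethoxychromen-4-one
Conditions: NaBO3·4H2O, THF–H2O, rt
Reagents that add atoms: sodium perborate (NaBO3·4H2O, Na2[B2(O2)2(OH)4]), [Na+].[Na+].O[B-]1(O)OO[B-](O)(O)OO1
Why: Oxidation of the carbon–boron bond; the peroxoborate adds to boron, C3 migrates to oxygen and the borate ester hydrolyses to the enol, which is the flavonol. Perborate is mild and nearly neutral, so the pyranone should not be opened.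

Step 13
Reactants: 21 2-(2,4-diisopropoxy-5-methoxyphenyl)-3-hydroxy-5,7,8-trimethoxychromen-4-one
Product: 22 2-(2,4-dihydroxy-5-methoxyphenyl)-3,5-dihydroxy-7,8-dimethoxychromen-4-one (the target)
Conditions: BCl3 (excess), CH2Cl2, −78 → 0 °C; then H2O
Reagents that add atoms: none
Why: Lewis acid ether cleavage; the two isopropyl aryl ethers ionise readily at boron, and the C5 methyl ether is removed through the six-membered boron chelate with the C4 carbonyl. The methyl ethers at C7, C8 and C5' have neither a secondary alkyl group nor a peri carbonyl and should survive at 0 °C.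

## Compound list

1 | 1,2,3,5-tetramethoxybenzene | COc1cc(OC)c(OC)c(OC)c1 | starting material
2 | 2,3,4,6-tetramethoxyphenyllithium | [Li]c1c(OC)cc(OC)c(OC)c1OC | intermediate (not isolated)
3 | methyl 2,3,4,6-tetramethoxybenzoate | COC(=O)c1c(OC)cc(OC)c(OC)c1OC | intermediate
4 | methyl 2-hydroxy-3,4,6-trimethoxybenzoate | COC(=O)c1c(OC)cc(OC)c(OC)c1O | intermediate
5 | isovanillin (3-hydroxy-4-methoxybenzaldehyde) | COc1ccc(C=O)cc1O | starting material
6 | 3-isopropoxy-4-methoxybenzaldehyde | COc1ccc(C=O)cc1OC(C)C | intermediate
7 | 3-isopropoxy-4-methoxyphenyl formate | COc1ccc(OC=O)cc1OC(C)C | intermediate (not isolated)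
8 | 3-isopropoxy-4-methoxyphenol | COc1ccc(O)cc1OC(C)C | intermediate
9 | 2,4-diisopropoxy-1-methoxybenzene | COc1ccc(OC(C)C)cc1OC(C)C | intermediate
10 | N-[(2,4-diisopropoxy-5-methoxyphenyl)methylidene]-N-methylmethanaminium chloride | COc1cc(C=[N+](C)C)c(OC(C)C)cc1OC(C)C.[Cl-] | intermediate (not isolated)
11 | 2,4-diisopropoxy-5-methoxybenzaldehyde | COc1cc(C=O)c(OC(C)C)cc1OC(C)C | intermediate
12 | (2,4-diisopropoxy-5-methoxyphenyl)methanol | COc1cc(CO)c(OC(C)C)cc1OC(C)C | intermediate
13 | methyl 2-[(2,4-diisopropoxy-5-methoxyphenyl)methoxy]-3,4,6-trimethoxybenzoate | COC(=O)c1c(OC)cc(OC)c(OC)c1OCc1cc(OC)c(OC(C)C)cc1OC(C)C | intermediate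
14 | lithium 2-(2,4-diisopropoxy-5-methoxyphenyl)-4,6,7-trimethoxybenzofuran-3-olate | COc1cc(OC)c2c([O-])c(-c3cc(OC)c(OC(C)C)cc3OC(C)C)oc2c1OC.[Li+] | intermediate (not isolated)
15 | 2-(2,4-diisopropoxy-5-methoxyphenyl)-3-(tert-butyldimethylsilyloxy)-4,6,7-trimethoxybenzofuran | COc1cc(OC)c2c(O[Si](C)(C)C(C)(C)C)c(-c3cc(OC)c(OC(C)C)cc3OC(C)C)oc2c1OC | intermediate (key-step precursor)
16 | bromoform | BrC(Br)Br | starting material
17 | 1,1-dibromo-6b-(tert-butyldimethylsilyloxy)-1a-(2,4-diisopropoxy-5-methoxyphenyl)-3,4,6-trimethoxy-1a,6b-dihydro-1H-cyclopropa[b]benzofuran (racemic; the ring fusion can only be cis) | COc1cc(OC)c2c(c1OC)OC1(c3cc(OC)c(OC(C)C)cc3OC(C)C)C(Br)(Br)C21O[Si](C)(C)C(C)(C)C | intermediate (not isolated)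
18 | 3-bromo-4-(tert-butyldimethylsilyloxy)-2-(2,4-diisopropoxy-5-methoxyphenyl)-5,7,8-trimethoxychromenylium bromide | COc1cc(OC)c2c(O[Si](C)(C)C(C)(C)C)c(Br)c(-c3cc(OC)c(OC(C)C)cc3OC(C)C)[o+]c2c1OC.[Br-] | intermediate (not isolated)
19 | 3-bromo-2-(2,4-diisopropoxy-5-methoxyphenyl)-5,7,8-trimethoxychromen-4-one | COc1cc(OC)c2c(=O)c(Br)c(-c3cc(OC)c(OC(C)C)cc3OC(C)C)oc2c1OC | intermediate (key-step product)
20 | 2-(2,4-diisopropoxy-5-methoxyphenyl)-5,7,8-trimethoxy-3-(4,4,5,5-tetramethyl-1,3,2-dioxaborolan-2-yl)chromen-4-one | COc1cc(OC)c2c(=O)c(B3OC(C)(C)C(C)(C)O3)c(-c3cc(OC)c(OC(C)C)cc3OC(C)C)oc2c1OC | intermediate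
21 | 2-(2,4-diisopropoxy-5-methoxyphenyl)-3-hydroxy-5,7,8-trimethoxychromen-4-one | COc1cc(OC)c2c(=O)c(O)c(-c3cc(OC)c(OC(C)C)cc3OC(C)C)oc2c1OC | intermediate
22 | 2-(2,4-dihydroxy-5-methoxyphenyl)-3,5-dihydroxy-7,8-dimethoxychromen-4-one | COc1cc(-c2oc3c(OC)c(OC)cc(O)c3c(=O)c2O)c(O)cc1O | target

## Step count and least certain steps

Total step count: 13. Longest linear sequence: 11 steps (steps 3 to 13, from 5); ring A enters through the two-step branch 1 → 4.

**Step 10 (key step).** Three processes could divert it.
- The silyl group may be lost to tert-butoxide before the carbene arrives; the free enolate is then attacked at C2 and protonated, so a dihalomethyl group is attached without ring growth.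
- Addition to a tetrasubstituted double bond flanked by the C4 methoxy and an ortho-substituted aryl ring may be slow, so the carbene is consumed by alkoxide.
- The pyrylium ion may be captured at C2 by tert-butoxide before it is desilylated.

Fallback: the route sets out from 15 and rejoins at 21, replacing steps 10 to 12 with a base-free one-carbon insertion. Simmons–Smith cyclopropanation (Et2Zn, CH2I2, CH2Cl2) should give the siloxycyclopropane 6b-(tert-butyldimethylsilyloxy)-1a-(2,4-diisopropoxy-5-methoxyphenyl)-3,4,6-trimethoxy-1a,6b-dihydro-1H-cyclopropa[b]benzofuran F1. FeCl3 in DMF then cleaves the ring-fusion bond oxidatively (one-electron oxidation, scission to the C2 radical stabilised by O1 and ring B, further oxidation and loss of a proton) to give 2-(2,4-diisopropoxy-5-methoxyphenyl)-5,7,8-trimethoxychromen-4-one F2. Dimethyldioxirane epoxidises C2=C3 to 1a-(2,4-diisopropoxy-5-methoxyphenyl)-3,4,6-trimethoxy-1a,7a-dihydro-7H-oxireno[2,3-b]chromen-7-one F3, which a trace of acid isomerises to 21.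

**Step 9.** The benzylic hydrogens of 13 sit on a ring with three donor substituents, so deprotonation may be incomplete or misdirected toward a ring position between two alkoxy groups. Silylation of the crowded enolate oxygen may also lag, exposing the enolate to air oxidation at C2 on work-up.

Fallback: the route sets out from 1 and 9 and rejoins at 15, making the C2–aryl bond by cross-coupling instead.
- Friedel–Crafts acylation of 1 with chloroacetyl chloride and AlCl3, with loss of the buttressed ortho methyl, should give 2-chloro-1-(2-hydroxy-3,4,6-trimethoxyphenyl)ethanone F4.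
- NaOAc in ethanol closes it to 4,6,7-trimethoxybenzofuran-3(2H)-one F5.
- N-Bromosuccinimide brominates 9 at C5 to 1-bromo-2,4-diisopropoxy-5-methoxybenzene F6.
- Palladium-catalysed α-arylation of the enolate of F5 with F6 (Pd2(dba)3, XPhos, NaOtBu, toluene) gives 2-(2,4-diisopropoxy-5-methoxyphenyl)-4,6,7-trimethoxybenzofuran-3(2H)-one F7.
- TBSOTf and Et3N convert F7 into 15.

**Step 11.** The C3–Br bond lies between the carbonyl and a twisted ortho-substituted aryl ring, so oxidative addition and transmetalation may be slow. Hydrodebromination, or protodeboronation of the hindered alkenylboronate, may then overtake borylation.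

Fallback: the route sets out from 19 and rejoins at 21 without palladium. Bromine–magnesium exchange with iPrMgCl·LiCl at −40 °C gives [2-(2,4-diisopropoxy-5-methoxyphenyl)-5,7,8-trimethoxy-4-oxochromen-3-yl]magnesium chloride F8. B(OMe)3 converts it into dimethyl [2-(2,4-diisopropoxy-5-methoxyphenyl)-5,7,8-trimethoxy-4-oxochromen-3-yl]boronate F9, which perborate oxidises in the same flask to 21.

**Step 13.** Three ether cleavages of different rates run in one flask. A methyl at C8 or C5' (each ortho to another oxygen) may also be lost. Conversely, the C5 methyl may be retained because boron is tied up in the C3–O/C4=O chelate. The free polyphenol may also oxidise during a long exposure.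

Fallback: the route sets out from 21 and rejoins at 22, separating the two kinds of cleavage. MgI2·OEt2 in toluene–THF at 60 °C removes only the chelated C5 methyl (iodide attacks the methyl of the magnesium-bound ether) and gives 2-(2,4-diisopropoxy-5-methoxyphenyl)-3,5-dihydroxy-7,8-dimethoxychromen-4-one F10. BCl3 at −78 °C then removes only the isopropyl groups to give 22.

## Further compounds

F1 | step 10 | 6b-(tert-butyldimethylsilyloxy)-1a-(2,4-diisopropoxy-5-methoxyphenyl)-3,4,6-trimethoxy-1a,6b-dihydro-1H-cyclopropa[b]benzofuran (racemic, cis-fused) | COc1cc(OC)c2c(c1OC)OC1(c3cc(OC)c(OC(C)C)cc3OC(C)C)CC21O[Si](C)(C)C(C)(C)C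
F2 | step 10 | 2-(2,4-diisopropoxy-5-methoxyphenyl)-5,7,8-trimethoxychromen-4-one | COc1cc(OC)c2c(=O)cc(-c3cc(OC)c(OC(C)C)cc3OC(C)C)oc2c1OC
F3 | step 10 | 1a-(2,4-diisopropoxy-5-methoxyphenyl)-3,4,6-trimethoxy-1a,7a-dihydro-7H-oxireno[2,3-b]chromen-7-one (racemic, cis-fused) | COc1cc(OC)c2c(c1OC)OC1(c3cc(OC)c(OC(C)C)cc3OC(C)C)OC1C2=O
F4 | step 9 | 2-chloro-1-(2-hydroxy-3,4,6-trimethoxyphenyl)ethanone | COc1cc(OC)c(C(=O)CCl)c(O)c1OC
F5 | step 9 | 4,6,7-trimethoxybenzofuran-3(2H)-one | COc1cc(OC)c2c(c1OC)OCC2=O
F6 | step 9 | 1-bromo-2,4-diisopropoxy-5-methoxybenzene | COc1cc(Br)c(OC(C)C)cc1OC(C)C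
F7 | step 9 | 2-(2,4-diisopropoxy-5-methoxyphenyl)-4,6,7-trimethoxybenzofuran-3(2H)-one (racemic) | COc1cc(OC)c2c(c1OC)OC(c1cc(OC)c(OC(C)C)cc1OC(C)C)C2=O
F8 | step 11 | [2-(2,4-diisopropoxy-5-methoxyphenyl)-5,7,8-trimethoxy-4-oxochromen-3-yl]magnesium chloride | COc1cc(OC)c2c(=O)c([Mg]Cl)c(-c3cc(OC)c(OC(C)C)cc3OC(C)C)oc2c1OC
F9 | step 11 | dimethyl [2-(2,4-diisopropoxy-5-methoxyphenyl)-5,7,8-trimethoxy-4-oxochromen-3-yl]boronate | COc1cc(OC)c2c(=O)c(B(OC)OC)c(-c3cc(OC)c(OC(C)C)cc3OC(C)C)oc2c1OC
F10 | step 13 | 2-(2,4-diisopropoxy-5-methoxyphenyl)-3,5-dihydroxy-7,8-dimethoxychromen-4-one | COc1cc(O)c2c(=O)c(O)c(-c3cc(OC)c(OC(C)C)cc3OC(C)C)oc2c1OC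
A1 | alternative 1 | 4'-benzyloxy-5,7,8,5'-tetramethoxyflavonol with the C3 oxygen and the C2' oxygen joined by a methylene bridge | COc1cc(OC)c2c(=O)c3OCOc4cc(OCc5ccccc5)c(OC)cc4-c3oc2c1OC
A2 | alternative 1 | 3-{[5-(benzyloxy)-2-bromo-4-methoxyphenoxy]methoxy}-5,7,8-trimethoxychromen-4-one | COc1cc(OC)c2c(=O)c(OCOc3cc(OCc4ccccc4)c(OC)cc3Br)coc2c1OC
A3 | alternative 2 | 2-[2,4-bis(benzyloxy)-5-methoxyphenyl]-7-methoxy-5-(methoxymethoxy)chromen-4-one | COCOc1cc(OC)cc2oc(-c3cc(OC)c(OCc4ccccc4)cc3OCc3ccccc3)cc(=O)c12
A4 | alternative 2 | 3-[2,4-bis(benzyloxy)-5-methoxyphenyl]prop-2-ynoic acid | COc1cc(C#CC(=O)O)c(OCc2ccccc2)cc1OCc1ccccc1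
A5 | alternative 2 | 4-methoxy-2-(methoxymethoxy)-6-(trimethylsilyl)phenyl trifluoromethanesulfonate | COCOc1cc(OC)cc([Si](C)(C)C)c1OS(=O)(=O)C(F)(F)F
A6 | alternative 3 | 3-benzyloxy-2-[2,4-bis(benzyloxy)-5-methoxyphenyl]-5,7-dihydroxy-8-methoxychromen-4-one | COc1c(O)cc(O)c2c(=O)c(OCc3ccccc3)c(-c3cc(OC)c(OCc4ccccc4)cc3OCc3ccccc3)oc12
A7 | alternative 3 | tert-butyl 4-{5-(benzyloxy)-6-[2,4-bis(benzyloxy)-5-methoxyphenyl]-4-oxo-4H-pyran-2-yl}-4-methoxy-3-oxobutanoate (racemic) | CC(C)(C)OC(=O)CC(=O)C(OC)c1cc(=O)c(OCc2ccccc2)c(-c2cc(OC)c(OCc3ccccc3)cc2OCc2ccccc2)o1
A8 | alternative 3 | kojic acid (5-hydroxy-2-(hydroxymethyl)-4H-pyran-4-one) | OCc1cc(=O)c(O)co1
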